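**Retrosynthetic overview**
1. The two MOM ethers (O3, O4') of 22 are removed last by acid methanolysis to give target 23.
2. The strategy rests on ring A (C4a, C5, C6, C7, C8, C8a): C5–OH para to C8–OMe, with C7–O-prenyl and C6–H between them, fused through C4a–C8a to pyranone ring C. This hydroquinone-monoether pattern is cut at C4a–C5 back to the 4-methoxy-4-(pyranon-2-yl)cyclobutenone 19 (Moore rearrangement).
3. 19 comes from pyranone 11, lithiated at the CH beside the ring oxygen, and prenyl semisquarate 16 (from diisopropyl squarate 12 and prenol 15), followed by O-methylation.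
4. 11 (ring C carrying ring B) comes from vanillin 1 and furan 3: furyl carbinol, Achmatowicz rearrangement, epoxidation, acid isomerisation to the 3-hydroxy-4-pyranone.
5. Order of ring formation: ring B is bought, ring C is built in steps 3–6, ring A is closed last in step 11.

Key step: step 11

Remark on the chemistry: the target has no stereocentre. Compounds 5–8, 13, 19 and 21 are racemic (6–8 also diastereomeric mixtures), and all their stereocentres are destroyed later, so no stereocontrol is needed. C6 of pyranone 11 becomes C8a of the flavone and C5 of 11 becomes C4a.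

**Route**

Step 1
Reactants: 1 vanillin
Product: 2 3-methoxy-4-(methoxymethoxy)benzaldehyde
Conditions: MOMCl, iPr2NEt, CH2Cl2, 0 °C → rt
Reagents that add atoms: chloromethyl methyl ether (MOMCl), COCCl
Why: O-alkylation of the phenol (Williamson-type acetal formation) masks the acidic OH so that the aldehyde can take an organolithium in step 2.

Step 2
Reactants: 3 furan; 2 3-methoxy-4-(methoxymethoxy)benzaldehyde
Product: 5 racemic (furan-2-yl)[3-methoxy-4-(methoxymethoxy)phenyl]methanol, via 2-furyllithium 4 (not isolated)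
Conditions: n-BuLi, THF, 0 °C; then 2, –78 → 0 °C; H2O
Reagents that add atoms: none
Why: alpha-lithiation of furan and 1,2-addition of the heteroaryllithium to the aldehyde should give the furyl carbinol, whose racemic stereocentre is erased in step 6.

Step 3
Reactants: 5 racemic (furan-2-yl)[3-methoxy-4-(methoxymethoxy)phenyl]methanol
Product: 6 6-hydroxy-2-[3-methoxy-4-(methoxymethoxy)phenyl]-2H-pyran-3(6H)-one (racemic mixture of diastereomers)
Conditions: NBS, NaHCO3, THF/H2O (4:1), 0 °C
Reagents that add atoms: water, O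
Why: Achmatowicz rearrangement; the furan is oxidised far faster than the aryl ring is brominated, and the buffer protects the acid-labile carbinol and MOM ether.

Step 4
Reactants: 6 6-hydroxy-2-[3-methoxy-4-(methoxymethoxy)phenyl]-2H-pyran-3(6H)-one
Product: 7 6-methoxy-2-[3-methoxy-4-(methoxymethoxy)phenyl]-2H-pyran-3(6H)-one (racemic mixture of diastereomers)
Conditions: HC(OMe)3, MeOH, PPTS (cat.), rt
Reagents that add atoms: methanol, CO; trimethyl orthoformate, COC(OC)OC (either may deliver the methoxy group)
Why: acid-catalysed acetalisation of the lactol through the conjugated oxocarbenium ion gives a base-stable methyl acetal for the epoxidation, under acid too weak to cleave the aryl MOM ether.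

Step 5
Reactants: 7 6-methoxy-2-[3-methoxy-4-(methoxymethoxy)phenyl]-2H-pyran-3(6H)-one
Product: 8 2-methoxy-4-[3-methoxy-4-(methoxymethoxy)phenyl]-3,7-dioxabicyclo[4.1.0]heptan-5-one (the 4,5-epoxide of 7; racemic, configuration inconsequential)
Conditions: 30% aq. H2O2, NaOH (cat.), MeOH, 0 °C
Reagents that add atoms: hydrogen peroxide, OO
Why: Weitz–Scheffer nucleophilic epoxidation of the enone raises C4 to the oxidation level the gamma-pyranone needs and leaves the electron-rich arene untouched.

Step 6
Reactants: 8 2-methoxy-4-[3-methoxy-4-(methoxymethoxy)phenyl]-3,7-dioxabicyclo[4.1.0]heptan-5-one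
Product: 10 3-hydroxy-2-(4-hydroxy-3-methoxyphenyl)-4H-pyran-4-one, via 3-hydroxy-2-[3-methoxy-4-(methoxymethoxy)phenyl]-4H-pyran-4-one 9 (not isolated)
Conditions: 2 M aq. H2SO4, 1,4-dioxane, 90 °C
Reagents that add atoms: none
Why: acid opens the alpha,beta-epoxy ketone to the 3,4-dioxygenated (diosphenol) level, enolisation toward the benzylic C2 and beta-elimination of methanol from C6 then give the 3-hydroxy-4-pyranone (the maltol-type isomerisation), and the aryl MOM ether is hydrolysed in the same pot by design.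

Step 7
Reactants: 10 3-hydroxy-2-(4-hydroxy-3-methoxyphenyl)-4H-pyran-4-one
Product: 11 3-(methoxymethoxy)-2-[3-methoxy-4-(methoxymethoxy)phenyl]-4H-pyran-4-one
Conditions: MOMCl (3 equiv), iPr2NEt, CH2Cl2, 0 °C → rt
Reagents that add atoms: chloromethyl methyl ether (MOMCl), COCCl
Why: double O-alkylation of the enolic 3-OH and the phenol removes both acidic protons before the lithiation and installs groups that come off together at the end.

Step 8
Reactants: 12 diisopropyl squarate
Product: 14 3-isopropoxycyclobut-3-ene-1,2-dione, via 4-hydroxy-2,3-diisopropoxycyclobut-2-en-1-one 13 (not isolated)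
Conditions: LiAlH(OtBu)3, THF, –78 → 0 °C, aq. HCl work-up; then conc. HCl, CH2Cl2, rt
Reagents that add atoms: water, O
Why: the mild hydride adds once to one of the two equivalent carbonyls, and acid then ionises the allylic hydroxyl and hydrolyses the alkoxy-stabilised cation with loss of isopropanol (1,2-reduction followed by allylic transposition to the semisquarate).

Step 9
Reactants: 14 3-isopropoxycyclobut-3-ene-1,2-dione; 15 prenol (3-methylbut-2-en-1-ol)
Product: 16 3-[(3-methylbut-2-en-1-yl)oxy]cyclobut-3-ene-1,2-dione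
Conditions: prenol (10 equiv), Et3N (0.1 equiv), CH2Cl2, rt; volatiles removed in vacuo, cycle repeated
Reagents that add atoms: none
Why: addition–elimination of the alcohol at the alkoxy-bearing carbon of the vinylogous ester (transetherification of a squarate ester) is reversible, so excess prenol and removal of the more volatile isopropanol should drive it to the prenyl ester at a temperature too low for the allyl vinyl ether to rearrange.

Step 10
Reactants: 11 3-(methoxymethoxy)-2-[3-methoxy-4-(methoxymethoxy)phenyl]-4H-pyran-4-one; 16 3-[(3-methylbut-2-en-1-yl)oxy]cyclobut-3-ene-1,2-dione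
Product: 19 racemic 4-methoxy-4-{5-(methoxymethoxy)-6-[3-methoxy-4-(methoxymethoxy)phenyl]-4-oxo-4H-pyran-2-yl}-3-[(3-methylbut-2-en-1-yl)oxy]cyclobut-2-en-1-one, via 6-lithiopyranone 17 (not isolated), via lithium tertiary alkoxide 18 (not isolated)
Conditions: lithium 2,2,6,6-tetramethylpiperidide (from 2,2,6,6-tetramethylpiperidine, n-BuLi), THF, –78 °C; then 16, –78 °C; then MeOTf (1.1 equiv), –78 → 0 °C
Reagents that add atoms: methyl trifluoromethanesulfonate (MeOTf), COS(=O)(=O)C(F)(F)F
Why: the hindered amide should remove H6, the most acidic ring proton beside the ring oxygen and beta to the carbonyl (deprotonative lithiation as known for chromones, 4-pyridones and uracils), the vinyllithium should add to the ketone-like carbonyl next to the alkoxy-bearing carbon of 16 in preference to the vinylogous ester carbonyl, and the alkoxide is capped by O-methylation; the new quaternary centre is racemic and is destroyed in step 11.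

Step 11
Reactants: 19 racemic 4-methoxy-4-{5-(methoxymethoxy)-6-[3-methoxy-4-(methoxymethoxy)phenyl]-4-oxo-4H-pyran-2-yl}-3-[(3-methylbut-2-en-1-yl)oxy]cyclobut-2-en-1-one
Product: 22 5-hydroxy-8-methoxy-3-(methoxymethoxy)-2-[3-methoxy-4-(methoxymethoxy)phenyl]-7-[(3-methylbut-2-en-1-yl)oxy]-4H-chromen-4-one, via (Z)-dienylketene 20 (not isolated), via ring-fused cyclohexadienone 21 (not isolated)
Conditions: PhMe (0.02 M, degassed), 110 °C
Reagents that add atoms: none
Why: Thermal conrotatory 4π ring opening of cyclobutenone 19 breaks its C1–C4 bond and, because the 4-methoxy donor rotates outward, gives the (Z)-dienylketene 20 with the pyranone C5=C6 bond folded in beside the ketene carbon. Ring A then closes by thermal disrotatory 6π electrocyclisation, the electrophilic ketene carbon bonding to the nucleophilic enol-ether beta-carbon of the pyranone (C5 of 11, the future C4a) to form C4a–C5 and dienone 21, whose doubly activated C4a–H tautomerises to the C5 phenol hydrogen-bonded to the C4 carbonyl. The closest known reaction type is the Moore rearrangement of 4-alkenyl- and 4-heteroaryl-4-alkoxycyclobutenones to annulated hydroquinone monoethers. No stereocentre survives, since the quaternary centre of 19 and the transient C4a centre of 21 both become sp2. The selectivity needed is torquoselectivity (pyranonyl inward), secured by the outward preference of the methoxy group, while the placement of C5–OH, C6–H, C7–O-prenyl and C8–OMe is fixed by the constitution of 19. The temperature is well below that expected for [3,3] shift of a prenyl enol or aryl ether, and high dilution should suppress ketene dimerisation.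

Step 12
Reactants: 22 5-hydroxy-8-methoxy-3-(methoxymethoxy)-2-[3-methoxy-4-(methoxymethoxy)phenyl]-7-[(3-methylbut-2-en-1-yl)oxy]-4H-chromen-4-one
Product: 23 3,5-dihydroxy-2-(4-hydroxy-3-methoxyphenyl)-8-methoxy-7-[(3-methylbut-2-en-1-yl)oxy]-4H-chromen-4-one (target, CNP0210396.0)
Conditions: HCl (1.25 M in MeOH), MeOH/THF, rt → 40 °C
Reagents that add atoms: none
Why: acid-catalysed acetal exchange with methanol removes both MOM ethers under conditions mild enough for the aryl prenyl ether and the two methyl ethers to survive.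

**Compound list**
1 | vanillin | COc1cc(C=O)ccc1O | starting material
2 | 3-methoxy-4-(methoxymethoxy)benzaldehyde | COCOc1ccc(C=O)cc1OC | intermediate
3 | furan | c1ccoc1 | starting material
4 | 2-furyllithium | [Li]c1ccco1 | intermediate
5 | racemic (furan-2-yl)[3-methoxy-4-(methoxymethoxy)phenyl]methanol | COCOc1ccc(C(O)c2ccco2)cc1OC | intermediate
6 | 6-hydroxy-2-[3-methoxy-4-(methoxymethoxy)phenyl]-2H-pyran-3(6H)-one (racemic, diastereomer mixture) | COCOc1ccc(C2OC(O)C=CC2=O)cc1OC | intermediate
7 | 6-methoxy-2-[3-methoxy-4-(methoxymethoxy)phenyl]-2H-pyran-3(6H)-one (racemic, diastereomer mixture) | COCOc1ccc(C2OC(OC)C=CC2=O)cc1OC | intermediate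
8 | 2-methoxy-4-[3-methoxy-4-(methoxymethoxy)phenyl]-3,7-dioxabicyclo[4.1.0]heptan-5-one (racemic, diastereomer mixture) | COCOc1ccc(C2OC(OC)C3OC3C2=O)cc1OC | intermediate
9 | 3-hydroxy-2-[3-methoxy-4-(methoxymethoxy)phenyl]-4H-pyran-4-one | COCOc1ccc(-c2occc(=O)c2O)cc1OC | intermediate
10 | 3-hydroxy-2-(4-hydroxy-3-methoxyphenyl)-4H-pyran-4-one | COc1cc(-c2occc(=O)c2O)ccc1O | intermediate
11 | 3-(methoxymethoxy)-2-[3-methoxy-4-(methoxymethoxy)phenyl]-4H-pyran-4-one | COCOc1ccc(-c2occc(=O)c2OCOC)cc1OC | intermediate
12 | diisopropyl squarate (3,4-diisopropoxycyclobut-3-ene-1,2-dione) | CC(C)OC1=C(OC(C)C)C(=O)C1=O | starting material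
13 | racemic 4-hydroxy-2,3-diisopropoxycyclobut-2-en-1-one | CC(C)OC1=C(OC(C)C)C(O)C1=O | intermediate
14 | 3-isopropoxycyclobut-3-ene-1,2-dione | CC(C)OC1=CC(=O)C1=O | intermediate
15 | prenol (3-methylbut-2-en-1-ol) | CC(C)=CCO | starting material
16 | 3-[(3-methylbut-2-en-1-yl)oxy]cyclobut-3-ene-1,2-dione | CC(C)=CCOC1=CC(=O)C1=O | intermediate
17 | {5-(methoxymethoxy)-6-[3-methoxy-4-(methoxymethoxy)phenyl]-4-oxo-4H-pyran-2-yl}lithium | [Li]c1cc(=O)c(OCOC)c(-c2ccc(OCOC)c(OC)c2)o1 | intermediate
18 | racemic lithium 1-{5-(methoxymethoxy)-6-[3-methoxy-4-(methoxymethoxy)phenyl]-4-oxo-4H-pyran-2-yl}-2-[(3-methylbut-2-en-1-yl)oxy]-4-oxocyclobut-2-en-1-olate | [Li]OC1(c2cc(=O)c(OCOC)c(-c3ccc(OCOC)c(OC)c3)o2)C(=O)C=C1OCC=C(C)C | intermediate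
19 | racemic 4-methoxy-4-{5-(methoxymethoxy)-6-[3-methoxy-4-(methoxymethoxy)phenyl]-4-oxo-4H-pyran-2-yl}-3-[(3-methylbut-2-en-1-yl)oxy]cyclobut-2-en-1-one | O=C1C=C(OCC=C(C)C)C1(OC)c1cc(=O)c(OCOC)c(-c2ccc(OCOC)c(OC)c2)o1 | intermediate
20 | (3Z)-4-methoxy-4-{5-(methoxymethoxy)-6-[3-methoxy-4-(methoxymethoxy)phenyl]-4-oxo-4H-pyran-2-yl}-3-[(3-methylbut-2-en-1-yl)oxy]buta-1,3-dien-1-one | O=C=C/C(OCC=C(C)C)=C(/OC)c1cc(=O)c(OCOC)c(-c2ccc(OCOC)c(OC)c2)o1 | intermediate
21 | racemic 8-methoxy-3-(methoxymethoxy)-2-[3-methoxy-4-(methoxymethoxy)phenyl]-7-[(3-methylbut-2-en-1-yl)oxy]-4H-chromene-4,5(4aH)-dione | O=C1C=C(OCC=C(C)C)C(OC)=C2OC(-c3ccc(OCOC)c(OC)c3)=C(OCOC)C(=O)C12 | intermediate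
22 | 5-hydroxy-8-methoxy-3-(methoxymethoxy)-2-[3-methoxy-4-(methoxymethoxy)phenyl]-7-[(3-methylbut-2-en-1-yl)oxy]-4H-chromen-4-one | COCOc1ccc(-c2oc3c(OC)c(OCC=C(C)C)cc(O)c3c(=O)c2OCOC)cc1OC | intermediate
23 | 3,5-dihydroxy-2-(4-hydroxy-3-methoxyphenyl)-8-methoxy-7-[(3-methylbut-2-en-1-yl)oxy]-4H-chromen-4-one | COc1cc(-c2oc3c(OC)c(OCC=C(C)C)cc(O)c3c(=O)c2O)ccc1O | target

**Step count**
Total: 12 steps. Longest linear sequence: 10 steps (steps 1–7, 10, 11, 12); steps 8–9 form the convergent squarate branch.

**Steps most likely to fail**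

1. Step 10. Deprotonation may occur beside the carbonyl (C5) or on the aryl ring instead of at C6. The lithiated pyranone may add to unmetalated 11 before the electrophile arrives. MeOTf may also methylate the pyranone carbonyl. The fallback sets out from 11. Zincation with TMPZnCl·LiCl (THF, rt) and an I2 quench would give 2-iodo-5-(methoxymethoxy)-6-[3-methoxy-4-(methoxymethoxy)phenyl]-4H-pyran-4-one F1, whose regiochemistry can be confirmed before it is committed. Iodine–magnesium exchange (iPrMgCl·LiCl, THF, –40 °C) and addition to 16 would give, after aqueous work-up, the isolated racemic 4-hydroxy-4-{5-(methoxymethoxy)-6-[3-methoxy-4-(methoxymethoxy)phenyl]-4-oxo-4H-pyran-2-yl}-3-[(3-methylbut-2-en-1-yl)oxy]cyclobut-2-en-1-one F2. O-Methylation under neutral conditions (MeI, Ag2O, MeCN, rt) returns to the route at 19.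

2. Step 11. Ring closure onto the cross-conjugated pyranone double bond may be slow, so that a higher temperature is needed. At that temperature [3,3] shift or loss of the O-prenyl group, or ketene oligomerisation, may overtake the electrocyclisation. The fallback sets out from 14 and 11 and carries a benzyl ether through the thermolysis. Exchange of 14 with benzyl alcohol as in step 9 would give 3-(benzyloxy)cyclobut-3-ene-1,2-dione F3. Coupling with lithiated 11 and MeOTf as in step 10 would give racemic 3-(benzyloxy)-4-methoxy-4-{5-(methoxymethoxy)-6-[3-methoxy-4-(methoxymethoxy)phenyl]-4-oxo-4H-pyran-2-yl}cyclobut-2-en-1-one F4. Thermolysis in p-xylene at 140 °C (or hotter, in flow) would give 7-(benzyloxy)-5-hydroxy-8-methoxy-3-(methoxymethoxy)-2-[3-methoxy-4-(methoxymethoxy)phenyl]-4H-chromen-4-one F5. Hydrogenolysis (H2, palladium on carbon (Pd/C), EtOAc) would give 5,7-dihydroxy-8-methoxy-3-(methoxymethoxy)-2-[3-methoxy-4-(methoxymethoxy)phenyl]-4H-chromen-4-one F6. Its free 7-OH should be alkylated selectively over the chelated 5-OH (prenyl bromide, K2CO3, acetone, rt), returning to the route at 22.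

3. Step 9. The base-catalysed alkoxy exchange may stall at a mixture of isopropyl and prenyl esters, or the unsubstituted semisquarate may oligomerise under amine catalysis. The fallback sets out from 14 and makes the ester irreversibly. Hydrolysis (aq. HCl, THF, rt) would give 3-hydroxycyclobut-3-ene-1,2-dione (semisquaric acid) F7. Silver-assisted O-alkylation of this strong vinylogous acid (Ag2O, prenyl bromide, MeCN, rt, dark) returns to the route at 16.

**Further compounds**
F1 | step 10 | 2-iodo-5-(methoxymethoxy)-6-[3-methoxy-4-(methoxymethoxy)phenyl]-4H-pyran-4-one | COCOc1ccc(-c2oc(I)cc(=O)c2OCOC)cc1OC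
F2 | step 10 | racemic 4-hydroxy-4-{5-(methoxymethoxy)-6-[3-methoxy-4-(methoxymethoxy)phenyl]-4-oxo-4H-pyran-2-yl}-3-[(3-methylbut-2-en-1-yl)oxy]cyclobut-2-en-1-one | O=C1C=C(OCC=C(C)C)C1(O)c1cc(=O)c(OCOC)c(-c2ccc(OCOC)c(OC)c2)o1
F3 | step 11 | 3-(benzyloxy)cyclobut-3-ene-1,2-dione | O=C1C=C(OCc2ccccc2)C1=O
F4 | step 11 | racemic 3-(benzyloxy)-4-methoxy-4-{5-(methoxymethoxy)-6-[3-methoxy-4-(methoxymethoxy)phenyl]-4-oxo-4H-pyran-2-yl}cyclobut-2-en-1-one | O=C1C=C(OCc2ccccc2)C1(OC)c1cc(=O)c(OCOC)c(-c2ccc(OCOC)c(OC)c2)o1
F5 | step 11 | 7-(benzyloxy)-5-hydroxy-8-methoxy-3-(methoxymethoxy)-2-[3-methoxy-4-(methoxymethoxy)phenyl]-4H-chromen-4-one | COCOc1ccc(-c2oc3c(OC)c(OCc4ccccc4)cc(O)c3c(=O)c2OCOC)cc1OC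
F6 | step 11 | 5,7-dihydroxy-8-methoxy-3-(methoxymethoxy)-2-[3-methoxy-4-(methoxymethoxy)phenyl]-4H-chromen-4-one | COCOc1ccc(-c2oc3c(OC)c(O)cc(O)c3c(=O)c2OCOC)cc1OC
F7 | step 9 | 3-hydroxycyclobut-3-ene-1,2-dione (semisquaric acid) | O=C1C=C(O)C1=O
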